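(The numbers in the tables are calculated for an exercise, noise included.)

From the amber run to the teal run the charge of solid substrate grew by a factor of 4.00, while the fraction standing as target at 15.0 min shrank by a factor of 3.46, so I looked at their product. Amber read 0.0731 M and teal read 0.0845 M for what I call the held target, the plateau fraction times the charge.

common to all: reagent 1.05 equiv

|  | solid substrate | remark | time |
|---|---|---|---|
| amber | 0.12 M | run made earlier |  |
| teal | 0.48 M | run made earlier |  |
| flask | 0.24 M |  | 15 min |

| run | time / min | target / % | dissolved substrate / % |
|---|---|---|---|
| amber | 1.33 | 23.0 | 7.9 |
| amber | 4.00 | 59.5 | 2.8 |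
| amber | 8.00 | 60.6 | 0.2 |
| amber | 10.0 | 61.3 | 0 |
| amber | 15.0 | 60.9 | 0.3 |
| teal | 3.00 | 4.0 | 0.5 |
| teal | 6.00 | 8.4 | 0.7 |
| teal | 10.0 | 17.6 | 0 |
| teal | 12.0 | 17.8 | 0.4 |
| teal | 15.0 | 17.6 | 0.1 |

(each reading ± 0.3 percentage points)

- in percentages every species weighs as the solid substrate in it: one side product A or side product B counts as two
- as a solid, counted per litre of solution: solid substrate
- on the list of suspects stand: solid substrate <-> dissolved substrate; solid substrate + target -> side product B; dissolved substrate + reagent -> target; dissolved substrate + target -> side product A
- at the start none of the solid substrate is in solution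
- dissolved substrate means what is dissolved; the solid is not counted in it

1. the target standing at 15 min, as a percentage of the solid substrate charged
2. concentration of dissolved substrate in solution at 15 min, in percent of saturation

The charge of the flask lies between those of the two runs, so my crude bracket was the two fractions themselves: at most 60.9 %, at least 17.6 %. I tightened it by assuming that the held target moves steadily with charge. Amber's value then gave a lower bound of 30.4 % of the flask's charge, and teal's gave an upper bound of 35.2 %. Dissolved substrate read 0.3 % in amber and 0.1 % in teal at 15.0 min, on the scale of the scatter of 0.3 percentage points, so I expected saturation near zero.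

The forecast said 35 % of target and 0 % of saturation, on the ground that “a larger solid load means more loss”. Its yield lay inside my bracket, close under the top.

The flask gave 35.2 % and 0 % of saturation, so the forecast held, and the yield stood at the top edge of my bracket, a held target of 0.0845 M.

    solid substrate ⇌ dissolved substrate, rate k1*(cs1 - [dissolved substrate]) while solid is left; crystals form when [dissolved substrate] > cs1 (solubility = 0.130 M, k = 0.00470 s⁻¹)
    solid substrate + target → side product B (k = 0.100 M⁻¹ s⁻¹)
    dissolved substrate + reagent → target (k = 0.640 M⁻¹ s⁻¹)
    dissolved substrate + target → side product A (k = 0.0290 M⁻¹ s⁻¹)

At 2.31 min in the flask, solid substrate consumed target 78 times faster than dissolved substrate did, a ratio of rates at that moment. The half-life of target by the step with the solid was then 1.0 min, shorter than the 15 min of the flask. On the neighbour charged with 0.60 M of solid substrate, teal's held target gives 14.1 % of the charge; computed, that neighbour stands at 14.2 %.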